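**Plan**
- Retrosynthesis: the two acetates are exchanged for silyl ethers, then the C2–C3 bond of the ten-membered carbocycle is cut. The enabling feature is that the C1 ketone and the (Z)-C4=C5 olefin are γ,δ-related, and the whole unit O=C1–C2–C3–C4=C5 lies inside the carbocycle.
- A retro-Claisen step turns this unit into C2H2=C1–O–C5H–C4(Me)=C3H2. The result is an eight-membered oxocane (O, C1, C10, C9, C8, C7, C6, C5) fused to the butenolide at C6–C7.
- Further cuts: O–C1 (alkynol hydroalkoxylation), C5–C6 (vinylogous aldol with methacrolein), C8–C9 (allylboration), and the butenolide itself (butynediol + vinyl Grignard + CO2).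
- Forward ring order: butenolide (step 1), oxocane (step 8), ten-membered carbocycle by a two-atom ring expansion (step 9).
- Stereochemistry: C8 comes from a chiral phosphoric acid. C6, together with the sacrificial C5, comes from a chiral Lewis base/SiCl4 catalyst. The 4Z geometry comes from the ring-constrained Claisen transition state.

Key step: step 9

Remark (numbering): germacrane numbering of the target is used for all compounds. C1 is the ketone, followed by C2, C3, C4(C15H3)=C5, C6 (lactone O), C7=C11 (butenolide), C8 (OAc), C9 and C10(=C14H2). C12 is the lactone C=O and C13 is CH2OAc.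
Remark (assumption): the sense of induction of (S)-TRIP (step 5) and of the (S,S)-bisphosphoramide (step 7) is assigned by analogy with aryl and enal substrates. If the opposite sense is found, the antipodal catalyst is used and nothing else changes. C5 is drawn R (5,6-anti) and is erased in step 9.

**Step 1**
Reactants: 1 but-2-yne-1,4-diol; 2 vinylmagnesium chloride
Product: 4 3-(hydroxymethyl)-4-vinylfuran-2(5H)-one, via oxamagnesacycle 3 (not isolated)
Conditions: 2 (4 equiv), THF, reflux; CO2 (g), 0 °C; 2 M HCl
Reagents that add atoms: carbon dioxide, O=C=O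
Why: Hydroxyl-directed anti-carbomagnesiation of the propargylic dialkoxide puts vinyl on C7 and magnesium on C11 cis to the C6 alkoxide (five-membered chelate 3), so carboxylation with retention and acidification should give a (Z)-γ-hydroxy acid that lactonises spontaneously to the fully substituted butenolide; no stereocentre is formed.

**Step 2**
Reactants: 4 3-(hydroxymethyl)-4-vinylfuran-2(5H)-one
Product: 5 3-[(tert-butyldimethylsilyloxy)methyl]-4-vinylfuran-2(5H)-one
Conditions: TBSCl, imidazole, CH2Cl2, 0 °C to rt
Reagents that add atoms: tert-butyldimethylsilyl chloride, CC(C)(C)[Si](C)(C)Cl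
Why: Standard silylation of a primary allylic alcohol; a silyl ether is carried instead of the final acetate because O13 sits β to the nucleophilic carbon C11 of the silyloxyfuran of steps 6–7 and must be a poor leaving group.

**Step 3**
Reactants: 5 3-[(tert-butyldimethylsilyloxy)methyl]-4-vinylfuran-2(5H)-one
Product: 7 4-[(tert-butyldimethylsilyloxy)methyl]-5-oxo-2,5-dihydrofuran-3-carbaldehyde, via secondary ozonide 6 (not isolated)
Conditions: O3, CH2Cl2, −78 °C (dye indicator); Me2S, −78 °C to rt
Reagents that add atoms: ozone, [O-][O+]=O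
Why: Ozonolysis should be chemoselective for the terminal vinyl group because the tetrasubstituted C7=C11 bond is deactivated by the lactone carbonyl, and reductive work-up of 6 gives the C8 aldehyde.

**Step 4**
Reactants: 8 2-methylbut-1-en-3-yne
Product: 10 2-(2-methylidenebut-3-yn-1-yl)-4,4,5,5-tetramethyl-1,3,2-dioxaborolane, via allyl-acetylide dianion 9 (not isolated)
Conditions: n-BuLi/KOt-Bu (2.1 equiv each), THF–hexane, −78 to −20 °C; i-PrOBpin (1.0 equiv), −78 °C; HCl/Et2O
Reagents that add atoms: 2-isopropoxy-4,4,5,5-tetramethyl-1,3,2-dioxaborolane, CC(C)OB1OC(C)(C)C(C)(C)O1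
Why: Superbase dimetalation at the acetylenic and allylic C–H bonds gives dianion 9, whose far more nucleophilic and symmetric allyl terminus is borylated selectively by one equivalent of borate, while the acetylide is reprotonated on quench (borylation of an allyl metal).

**Step 5**
Reactants: 7 4-[(tert-butyldimethylsilyloxy)methyl]-5-oxo-2,5-dihydrofuran-3-carbaldehyde; 10 2-(2-methylidenebut-3-yn-1-yl)-4,4,5,5-tetramethyl-1,3,2-dioxaborolane
Product: 12 (S)-4-(1-hydroxy-3-methylidenepent-4-yn-1-yl)-3-[(TBSO)methyl]furan-2(5H)-one, via pinacol borate ester 11 (not isolated)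
Conditions: (S)-TRIP (5 mol %), 4 Å MS, toluene, −40 °C; aq. NaHCO3
Reagents that add atoms: none
Why: Chiral-phosphoric-acid-catalysed allylboration runs through a closed chair transition state in which the acid hydrogen-bonds to the pseudo-axial boronate oxygen and to the formyl hydrogen, so the catalyst pocket selects the aldehyde face and sets C8 as S, with the butenolide playing the role of the aryl group of standard substrates.

**Step 6**
Reactants: 12 (S)-4-(1-hydroxy-3-methylidenepent-4-yn-1-yl)-3-[(TBSO)methyl]furan-2(5H)-one
Product: 13 2-(TIPSO)-3-[(TBSO)methyl]-4-[(1S)-3-methylidene-1-(TIPSO)pent-4-yn-1-yl]furan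
Conditions: TIPSOTf (2.4 equiv), Et3N (4 equiv), CH2Cl2, 0 °C to rt
Reagents that add atoms: triisopropylsilyl trifluoromethanesulfonate, CC(C)[Si](C(C)C)(C(C)C)OS(=O)(=O)C(F)(F)F
Why: Silyl triflate/amine silylates O8 and soft-enolises the butenolide by γ-deprotonation at C6, which is favoured over removal of C8–H or C13–H because only it gives an aromatic 2-silyloxyfuran; C8 is untouched.

**Step 7**
Reactants: 13 2-(TIPSO)-3-[(TBSO)methyl]-4-[(1S)-3-methylidene-1-(TIPSO)pent-4-yn-1-yl]furan; 14 methacrolein
Product: 16 (5S)-5-[(1R)-1-hydroxy-2-methylprop-2-en-1-yl]-3-[(TBSO)methyl]-4-[(1S)-3-methylidene-1-(TIPSO)pent-4-yn-1-yl]furan-2(5H)-one, via trichlorosilyl aldolate 15 (not isolated)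
Conditions: SiCl4 (1.2 equiv), (S,S)-binaphthyldiamine-derived bisphosphoramide (5 mol %), i-Pr2NEt (20 mol %), CH2Cl2, −78 °C; sat. aq. NaHCO3
Reagents that add atoms: silicon tetrachloride, Cl[Si](Cl)(Cl)Cl (retained only in 15)
Why: In this catalytic enantioselective vinylogous Mukaiyama aldol reaction the chiral phosphoramide-bound silicon cation activates methacrolein for 1,2-attack by C6, the only free nucleophilic furan position (C11 is blocked), through an open transition state, so aldehyde-face selection and anti topicity set C5 and C6 together; C6 epimers would be separable diastereomers because C8 is fixed.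

**Step 8**
Reactants: 16 (5S)-5-[(1R)-1-hydroxy-2-methylprop-2-en-1-yl]-3-[(TBSO)methyl]-4-[(1S)-3-methylidene-1-(TIPSO)pent-4-yn-1-yl]furan-2(5H)-one
Product: 17 (5R,6S,8S)-butenolide-fused 2,3-dimethylidene-8-isopropenyl-5-(TIPSO)oxocane (ring O–C1(=C2H2)–C10(=C14H2)–C9H2–C8–C7–C6–C5)
Conditions: IPrAuNTf2 (10 mol %), 4 Å MS, toluene, 40 °C, slow addition of 16 (final 2 mM); filtration through Et3N-washed basic alumina
Reagents that add atoms: none
Why: Proposed new method: LAu+ activates the terminal alkyne so that the internal carbon C1, whose developing positive charge is stabilised by C10=C14, is attacked anti by the only free hydroxyl (O5), and protodeauration then gives the exocyclic enol ether in an 8-exo-dig closure; the closest known reaction types are the gold(I)-catalysed exo-dig cycloisomerisation of alkynols to five- to seven-membered 2-methylene oxacycles and the intermolecular gold-catalysed addition of allylic alcohols to alkynes giving allyl vinyl ethers; the medium-ring closure is argued from the three sp2 ring atoms (C1, C10, C7) and the planar butenolide fusion, which remove rotors and transannular H/H contacts, from high dilution, and from the bulky TIPS group that keeps O8 out of the competing five-membered mode; no stereocentre is formed or touched.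

**Step 9**
Reactants: 17 (5R,6S,8S)-butenolide-fused 2,3-dimethylidene-8-isopropenyl-5-(TIPSO)oxocane
Product: 18 (4Z,6R,8S)-13-(TBSO)-8-(TIPSO)-1-oxogermacra-4,7(11),10(14)-trien-12,6-olide
Conditions: xylenes (2 mM), BHT (cat.), base-washed sealed vessel, 130 °C
Reagents that add atoms: none
Why: A concerted suprafacial [3,3]-sigmatropic (Claisen) shift of the allyl vinyl ether C2=C1–O–C5–C4=C3 embedded in 17 breaks the C5–O bond of the oxocane while C2–C3 forms, so the one-atom O bridge between C1 and C5 is replaced by the three-carbon bridge C2–C3–C4 and the eight-membered heterocycle becomes the ten-membered carbocycle, with O5 ending as the C1 ketone oxygen. The closest known reaction type is the ring-expanding Claisen rearrangement of 2-methylene-ω-alkenyl oxacycles (methylenated lactones to cyclooctenones, cyclic ketene acetals to unsaturated medium-ring lactones). The ten-membered ring is closed by pericyclic C2–C3 bond formation in a six-centre array bridged by C6–C10 (bicyclo[5.3.1]-type transition state) rather than by an end-to-end cyclisation, and the gain of the C=O bond makes it irreversible. No new stereocentre arises: C5 is erased, C6 and C8 are spectators (the C6 descriptor changes from S to R only through priorities), and the only stereochemical issue is the C4=C5 geometry. That geometry is secured by the ring, because the C6–C5–O–C1 torsion of an oxocane must stay gauche, which places C6 pseudo-axial on the six-centre array and delivers C6 cis to C3 (Z), whereas the E olefin would need an anti torsion that an eight-membered ring cannot hold. Chemoselectivity rests on neutral conditions (no enolisation of the butenolide), on high dilution against Diels–Alder dimerisation of the 2-oxydiene, and on the cross-conjugated diene having no 1,5-hydrogen-shift pathway.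

**Step 10**
Reactants: 18 (4Z,6R,8S)-13-(TBSO)-8-(TIPSO)-1-oxogermacra-4,7(11),10(14)-trien-12,6-olide
Product: 19 (4Z,6R,8S)-8,13-dihydroxy-1-oxogermacra-4,7(11),10(14)-trien-12,6-olide
Conditions: HF·pyridine, pyridine, THF, 0 °C to rt
Reagents that add atoms: none
Why: Fluoride cleavage of both silyl ethers under buffered, mildly acidic conditions avoids the base-induced removal of C6–H that would scramble C6 or give the γ-alkylidene butenolide; no stereocentre is touched.

**Step 11**
Reactants: 19 (4Z,6R,8S)-8,13-dihydroxy-1-oxogermacra-4,7(11),10(14)-trien-12,6-olide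
Product: 20 (4Z,6R,8S)-8,13-diacetoxy-1-oxogermacra-4,7(11),10(14)-trien-12,6-olide (target)
Conditions: Ac2O, pyridine, DMAP (cat.), CH2Cl2, 0 °C
Reagents that add atoms: acetic anhydride, CC(=O)OC(C)=O
Why: Nucleophile-catalysed acetylation of the primary C13 and secondary C8 alcohols proceeds with retention at C8, and the weak base and low temperature should keep the C13 acetate from vinylogous elimination.

**Compound list**
1 | but-2-yne-1,4-diol | OCC#CCO | starting material
2 | vinylmagnesium chloride | C=C[Mg]Cl | starting material
3 | oxamagnesacycle (chelated alkenylmagnesium alkoxide, not isolated) | C=CC1=C(CO[Mg]Cl)[Mg]OC1 | intermediate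
4 | 3-(hydroxymethyl)-4-vinylfuran-2(5H)-one | O=C1OCC(C=C)=C1CO | intermediate
5 | 3-[(tert-butyldimethylsilyloxy)methyl]-4-vinylfuran-2(5H)-one | O=C1OCC(C=C)=C1CO[Si](C)(C)C(C)(C)C | intermediate
6 | secondary ozonide of 5 (not isolated) | O=C1OCC(C2OCOO2)=C1CO[Si](C)(C)C(C)(C)C | intermediate
7 | 4-[(tert-butyldimethylsilyloxy)methyl]-5-oxo-2,5-dihydrofuran-3-carbaldehyde | O=CC1=C(CO[Si](C)(C)C(C)(C)C)C(=O)OC1 | intermediate
8 | 2-methylbut-1-en-3-yne | C=C(C)C#C | starting material
9 | allyl-acetylide dianion (K/Li counter-ions, not isolated) | [CH2-]C(=C)C#[C-] | intermediate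
10 | 2-(2-methylidenebut-3-yn-1-yl)-4,4,5,5-tetramethyl-1,3,2-dioxaborolane | C#CC(=C)CB1OC(C)(C)C(C)(C)O1 | intermediate
11 | pinacol borate ester of 12 (not isolated) | C#CC(=C)C[C@H](OB1OC(C)(C)C(C)(C)O1)C2=C(CO[Si](C)(C)C(C)(C)C)C(=O)OC2 | intermediate
12 | (S)-4-(1-hydroxy-3-methylidenepent-4-yn-1-yl)-3-[(TBSO)methyl]furan-2(5H)-one | C#CC(=C)C[C@H](O)C1=C(CO[Si](C)(C)C(C)(C)C)C(=O)OC1 | intermediate
13 | 2-(TIPSO)-3-[(TBSO)methyl]-4-[(1S)-3-methylidene-1-(TIPSO)pent-4-yn-1-yl]furan | C#CC(=C)C[C@H](O[Si](C(C)C)(C(C)C)C(C)C)c1coc(O[Si](C(C)C)(C(C)C)C(C)C)c1CO[Si](C)(C)C(C)(C)C | intermediate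
14 | methacrolein | C=C(C)C=O | starting material
15 | trichlorosilyl aldolate (not isolated) | C#CC(=C)C[C@H](O[Si](C(C)C)(C(C)C)C(C)C)C1=C(CO[Si](C)(C)C(C)(C)C)C(=O)O[C@@H]1[C@H](O[Si](Cl)(Cl)Cl)C(C)=C | intermediate
16 | (5S)-5-[(1R)-1-hydroxy-2-methylprop-2-en-1-yl]-3-[(TBSO)methyl]-4-[(1S)-3-methylidene-1-(TIPSO)pent-4-yn-1-yl]furan-2(5H)-one | C#CC(=C)C[C@H](O[Si](C(C)C)(C(C)C)C(C)C)C1=C(CO[Si](C)(C)C(C)(C)C)C(=O)O[C@@H]1[C@H](O)C(C)=C | intermediate
17 | (5R,6S,8S)-butenolide-fused 2,3-dimethylidene-8-isopropenyl-5-(TIPSO)oxocane | C=C2C(=C)C[C@H](O[Si](C(C)C)(C(C)C)C(C)C)C1=C(CO[Si](C)(C)C(C)(C)C)C(=O)O[C@@H]1[C@H](O2)C(C)=C | intermediate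
18 | (4Z,6R,8S)-13-(TBSO)-8-(TIPSO)-1-oxogermacra-4,7(11),10(14)-trien-12,6-olide | C=C1C[C@H](O[Si](C(C)C)(C(C)C)C(C)C)C2=C(CO[Si](C)(C)C(C)(C)C)C(=O)O[C@@H]2/C=C(/C)CCC1=O | intermediate
19 | (4Z,6R,8S)-8,13-dihydroxy-1-oxogermacra-4,7(11),10(14)-trien-12,6-olide | C=C1C[C@H](O)C2=C(CO)C(=O)O[C@@H]2/C=C(/C)CCC1=O | intermediate
20 | (4Z,6R,8S)-8,13-diacetoxy-1-oxogermacra-4,7(11),10(14)-trien-12,6-olide | C=C1C[C@H](OC(C)=O)C2=C(COC(C)=O)C(=O)O[C@@H]2/C=C(/C)CCC1=O | target

**Step count**
Total step count: 11.
Longest linear sequence: 10 (steps 1, 2, 3, 5, 6, 7, 8, 9, 10, 11 from but-2-yne-1,4-diol). Step 4 is a one-step side branch.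

**Steps most likely to fail**

1. Step 8. The eight-membered exo-dig closure may be outrun by three processes:
   - intermolecular addition;
   - hydration by adventitious water;
   - participation of the O8 silyl ether in a five-membered mode.

   The fallback sets out from 16 and returns at 18. The alkyne of 16 is first converted by the established gold(I)-catalysed double addition of methanol (Ph3PAuNTf2, MeOH/HC(OMe)3, rt) into the dimethyl ketal F1. This is then submitted to olefinic ketal Claisen conditions (2,4-dinitrophenol cat., toluene, 110 °C, 1 mM, 4 Å sieves in a Soxhlet head to remove methanol). Reversible alcohol exchange should give the cyclic mixed ketal F2. Loss of a second methanol gives 17 only as a steady-state species, and the irreversible [3,3] shift drains the equilibria to 18.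

2. Step 7. Facial selectivity at C6 may be poor if the resident C8 centre opposes the catalyst, and the strong Lewis acid may ionise the allylic silyl ethers. The fallback sets out from 13 and returns at 16.
   - The addition is run without a chiral catalyst (BF3·OEt2, CH2Cl2, −78 °C).
   - Compound 16 is separated by chromatography from the C6 epimer F3; the two are diastereomers because C8 is fixed.
   - The unwanted isomer is recycled by base equilibration of the butenolide γ-stereocentre (Et3N, CH2Cl2, rt, through the 2-oxidofuran) and re-separated. Kinetic catalyst control is thereby replaced by separation plus thermodynamic recycling.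

3. Step 9. Thermal dimerisation or decomposition of the 2-oxydiene may outrun the [3,3] shift at the temperature needed. The fallback sets out from 17 and returns at 18. The rearrangement is promoted at low temperature by triisobutylaluminium (CH2Cl2, −78 to 0 °C), the known Lewis-acid variant of the ring-expanding Claisen. In this variant the ketone is reduced in situ by β-hydride transfer to the C1 allylic alcohol F4. Oxidation of this allylic alcohol (MnO2, CH2Cl2, or Dess–Martin periodinane/NaHCO3) then restores enone 18.

**Further compounds**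
F1 | step 8 | dimethyl ketal of the C1 methyl ketone derived from 16 | CC(OC)(OC)C(=C)C[C@H](O[Si](C(C)C)(C(C)C)C(C)C)C1=C(CO[Si](C)(C)C(C)(C)C)C(=O)O[C@@H]1[C@H](O)C(C)=C
F2 | step 8 | eight-membered cyclic mixed methyl ketal (C1 unassigned) | CC2(OC)C(=C)C[C@H](O[Si](C(C)C)(C(C)C)C(C)C)C1=C(CO[Si](C)(C)C(C)(C)C)C(=O)O[C@@H]1[C@H](O2)C(C)=C
F3 | step 7 | C6 epimer of 16 | C#CC(=C)C[C@H](O[Si](C(C)C)(C(C)C)C(C)C)C1=C(CO[Si](C)(C)C(C)(C)C)C(=O)O[C@H]1[C@H](O)C(C)=C
F4 | step 9 | C1 allylic alcohol corresponding to 18 (C1 unassigned) | C=C1C[C@H](O[Si](C(C)C)(C(C)C)C(C)C)C2=C(CO[Si](C)(C)C(C)(C)C)C(=O)O[C@@H]2/C=C(/C)CCC1O
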